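**Retrosynthetic overview**
1. The strategy rests on the C5–C10 bond shared by rings A and B (C10 = angular C–CH3, C5 = angular C–OH), with Br on C1 of ring A beside C10 and the trans-diol on C4/C5. This is the pattern left when a bromonium ion closes a ten-membered 1(10),4-diene across the ring.
2. Target ⇒ 4,5-epoxide ⇒ C4=C5 octalin ⇒ (key step: C5–C10 and C1–Br) (E,E)-cyclodecadiene whose C5 carries silicon, bridged through Si–O to the C7 oxygen.
3. Ten-membered ring ⇒ C2–C3 bond by intramolecular alkylation of an allylic sulfone; C5-silyl tetrasubstituted alkene ⇒ tethered silylformylation of a 2-butynyl carbinol; C7 carbinol ⇒ chelation-controlled Grignard addition to a chloromethyl ketone.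
4. Ring order: ring C first (from 2,2-dimethylcyclopentane-1,3-dione), then the ten-membered ring, then rings A and B together in the key step.

Key step: step 24

Atom labels: decalin carbons C1–C10 in eudesmane order (C1 = CHBr, C4 = C(CH3)OH, C7 = carbinol carbon bearing ring C). Ring C carbons are C1'–C5' (C1' = quaternary C–CH3 bonded to C7, C2' = CHO, C4' = CHBr, C5' = C(CH3)2). "RC" = (1R,2S,4R)-4-bromo-2-(methoxymethoxy)-1,5,5-trimethylcyclopentyl.
Remark on the chemistry: silicon on C5 is tied to O7 as a dimethylsiloxane bridge, so it serves as leaving group, O7 protection and conformational lock at once; O2' is a methoxymethyl (MOM) ether.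
Assumption: 1, 13, 21 and all reagents are bought.

Step 1
Reactants: 1 2,2-dimethylcyclopentane-1,3-dione
Product: 2 (S)-3-hydroxy-2,2-dimethylcyclopentan-1-one
Conditions: baker's yeast (Saccharomyces cerevisiae), sucrose, H2O, 30 °C
Reagents that add atoms: none
Why: Enantiotopic-group-selective microbial monoreduction of a prochiral 2,2-disubstituted 1,3-diketone is established for this substrate class and should give the (S)-carbinol, the future C4' with oxygen on the face opposite to the final bromine.

Step 2
Reactants: 2 (S)-3-hydroxy-2,2-dimethylcyclopentan-1-one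
Product: 3 (S)-3-(tert-butyldimethylsilyloxy)-2,2-dimethylcyclopentan-1-one
Conditions: TBSCl, imidazole, DMF, rt
Reagents that add atoms: tert-butylchlorodimethylsilane, CC(C)(C)[Si](C)(C)Cl
Why: Routine O-silylation; the bulky silyl ether shields one ring face for step 5 and is removed by fluoride in step 8.

Step 3
Reactants: 3 (S)-3-(tert-butyldimethylsilyloxy)-2,2-dimethylcyclopentan-1-one
Product: 4 (S)-4-(tert-butyldimethylsilyloxy)-5,5-dimethylcyclopent-1-en-1-yl trifluoromethanesulfonate
Conditions: KHMDS, THF, −78 °C; PhNTf2, −78 → 0 °C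
Reagents that add atoms: N-phenylbis(trifluoromethanesulfonimide), O=S(=O)(N(c1ccccc1)S(=O)(=O)C(F)(F)F)C(F)(F)F
Why: Enolate O-sulfonylation; the ketone can enolise only away from the quaternary carbon, so one enol triflate should form.

Step 4
Reactants: 4 (S)-4-(tert-butyldimethylsilyloxy)-5,5-dimethylcyclopent-1-en-1-yl trifluoromethanesulfonate
Product: 5 methyl (S)-4-(tert-butyldimethylsilyloxy)-5,5-dimethylcyclopent-1-ene-1-carboxylate
Conditions: Pd(OAc)2 (5 mol %), PPh3 (10 mol %), CO (1 atm), MeOH, Et3N, DMF, 60 °C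
Reagents that add atoms: carbon monoxide, [C-]#[O+]; methanol, CO
Why: Palladium-catalysed methoxycarbonylation of an enol triflate (oxidative addition, CO insertion, methanolysis) puts the future C7 carbon on C1'.

Step 5
Reactants: 5 methyl (S)-4-(tert-butyldimethylsilyloxy)-5,5-dimethylcyclopent-1-ene-1-carboxylate
Product: 7 methyl (2S,4S)-4-(tert-butyldimethylsilyloxy)-2-hydroxy-5,5-dimethylcyclopentane-1-carboxylate (C1 epimers), via pinacol boronate 6 (not isolated)
Conditions: B2pin2, CuCl (5 mol %), DPEphos (5 mol %), NaOtBu (10 mol %), MeOH, THF, rt; then 30 % H2O2, 3 M NaOH, 0 °C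
Reagents that add atoms: hydrogen peroxide, OO (oxygen of the new OH); bis(pinacolato)diboron, CC1(C)OB(OC1(C)C)B1OC(C)(C)C(C)(C)O1 (boron of 6 only)
Why: Copper-catalysed conjugate borylation should deliver boron to the β-carbon anti to the silyloxy group (1,3-induction), and oxidation with retention then gives the C2' hydroxyl trans to the C4' oxygen; the C1 centre is reset in step 6.

Step 6
Reactants: 7 methyl (2S,4S)-4-(tert-butyldimethylsilyloxy)-2-hydroxy-5,5-dimethylcyclopentane-1-carboxylate
Product: 8 methyl (1R,2S,4S)-4-(tert-butyldimethylsilyloxy)-2-hydroxy-1,5,5-trimethylcyclopentane-1-carboxylate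
Conditions: LDA (2.2 equiv), THF, −78 → −20 °C; MeI, DMPU, −78 → 0 °C
Reagents that add atoms: iodomethane, CI
Why: Frater–Seebach alkylation: the dianion of the β-hydroxy ester is methylated anti to the neighbouring lithium alkoxide, which sets quaternary C1' with the ester cis to OH whatever the C1 configuration of 7.

Step 7
Reactants: 8 methyl (1R,2S,4S)-4-(tert-butyldimethylsilyloxy)-2-hydroxy-1,5,5-trimethylcyclopentane-1-carboxylate
Product: 9 methyl (1R,2S,4S)-4-(tert-butyldimethylsilyloxy)-2-(methoxymethoxy)-1,5,5-trimethylcyclopentane-1-carboxylate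
Conditions: MOMCl, i-Pr2NEt, Bu4NI (cat.), CH2Cl2, 40 °C
Reagents that add atoms: chloromethyl methyl ether, COCCl
Why: Williamson-type acetalisation; the MOM ether makes O2' non-nucleophilic yet able to chelate magnesium in step 15.

Step 8
Reactants: 9 methyl (1R,2S,4S)-4-(tert-butyldimethylsilyloxy)-2-(methoxymethoxy)-1,5,5-trimethylcyclopentane-1-carboxylate
Product: 10 methyl (1R,2S,4S)-4-hydroxy-2-(methoxymethoxy)-1,5,5-trimethylcyclopentane-1-carboxylate
Conditions: HF·pyridine, pyridine, THF, 0 °C → rt
Reagents that add atoms: none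
Why: Fluoride-driven silyl ether cleavage (Si–F bond formation) leaves the MOM acetal and the ester untouched.

Step 9
Reactants: 10 methyl (1R,2S,4S)-4-hydroxy-2-(methoxymethoxy)-1,5,5-trimethylcyclopentane-1-carboxylate
Product: 11 methyl (1R,2S,4R)-4-bromo-2-(methoxymethoxy)-1,5,5-trimethylcyclopentane-1-carboxylate
Conditions: CBr4, PPh3, 2,6-lutidine, toluene, 60 °C
Reagents that add atoms: carbon tetrabromide, BrC(Br)(Br)Br
Why: Appel reaction: SN2 displacement of the alkoxyphosphonium by bromide inverts C4', so bromine ends cis to O2' and to the ester; the oxygen was placed trans in steps 1 and 5 for this purpose.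

Step 10
Reactants: 11 methyl (1R,2S,4R)-4-bromo-2-(methoxymethoxy)-1,5,5-trimethylcyclopentane-1-carboxylate
Product: 12 1-RC-2-chloroethan-1-one
Conditions: ICH2Cl (3 equiv), MeLi·LiBr (3 equiv), THF, −78 °C; AcOH, −78 °C
Reagents that add atoms: chloroiodomethane, ClCI
Why: Ester homologation with chloromethyllithium made in situ: the tetrahedral lithium adduct persists at −78 °C, so the chloromethyl ketone is released only on quench.

Step 11
Reactants: 13 but-3-yn-1-ol
Product: 15 (E)-3-methylpent-2-ene-1,5-diol, via alkenylalane 14 (not isolated)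
Conditions: Me3Al (3 equiv), Cp2ZrCl2 (0.25 equiv), CH2Cl2, 0 °C → rt; n-BuLi, THF, −78 °C; (CH2O)n, → rt; aq. HCl
Reagents that add atoms: trimethylaluminium, C[Al](C)C; paraformaldehyde (formaldehyde unit), C=O
Why: Negishi carboalumination adds CH3 and Al syn across the terminal alkyne, and the derived alanate is hydroxymethylated with retention, fixing the (E)-trisubstituted alkene that becomes C1=C10.

Step 12
Reactants: 15 (E)-3-methylpent-2-ene-1,5-diol
Product: 16 (E)-5-chloro-3-methylpent-3-en-1-ol
Conditions: NCS, Me2S, CH2Cl2, −20 → 0 °C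
Reagents that add atoms: N-chlorosuccinimide, O=C1CCC(=O)N1Cl
Why: Corey–Kim chlorination converts only the allylic alcohol into the chloride and leaves the saturated primary alcohol.

Step 13
Reactants: 16 (E)-5-chloro-3-methylpent-3-en-1-ol
Product: 17 (E)-3-methyl-5-(phenylsulfanyl)pent-3-en-1-ol
Conditions: PhSNa, DMF, 0 °C
Reagents that add atoms: sodium benzenethiolate, [Na+].[S-]c1ccccc1
Why: SN2 displacement of a primary allylic chloride by thiolate; the sulfide is a sulfone precursor that survives the organometallic steps.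

Step 14
Reactants: 17 (E)-3-methyl-5-(phenylsulfanyl)pent-3-en-1-ol
Product: 18 (E)-(5-bromo-3-methylpent-2-en-1-yl)(phenyl)sulfane
Conditions: CBr4, PPh3, CH2Cl2, 0 °C
Reagents that add atoms: carbon tetrabromide, BrC(Br)(Br)Br
Why: Appel bromination of an unhindered primary alcohol.

Step 15
Reactants: 12 1-RC-2-chloroethan-1-one; 18 (E)-(5-bromo-3-methylpent-2-en-1-yl)(phenyl)sulfane
Product: 20 2-RC-2-[(E)-3-methyl-5-(phenylsulfanyl)pent-3-en-1-yl]oxirane (C7 as in the target), via chlorohydrin 19 (not isolated)
Conditions: 18, Mg, Et2O; added to 12 and MgBr2·OEt2 in CH2Cl2, −78 °C; then K2CO3, MeOH, rt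
Reagents that add atoms: none
Why: Chelation-controlled Grignard 1,2-addition (Cram chelate): magnesium bridges the ketone oxygen and the C2' MOM oxygen, the reagent enters from the exposed face of the chelate on the side of the C1' methyl and sets C7, and base then closes the chlorohydrin to the epoxide whose CH2 is C6.

Step 16
Reactants: 20 2-RC-2-[(E)-3-methyl-5-(phenylsulfanyl)pent-3-en-1-yl]oxirane; 21 1-propynyllithium
Product: 22 (E)-8-methyl-10-(phenylsulfanyl)-5-RC-dec-8-en-2-yn-5-ol
Conditions: 21 (3 equiv), BF3·OEt2 (3 equiv), THF, −78 °C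
Reagents that add atoms: none
Why: Lewis-acid-assisted alkynylation opens the 2,2-disubstituted epoxide by SN2 at its CH2 terminus, so C7 is untouched and becomes the tertiary carbinol.

Step 17
Reactants: 22 (E)-8-methyl-10-(phenylsulfanyl)-5-RC-dec-8-en-2-yn-5-ol
Product: 23 (E)-8-methyl-10-(phenylsulfonyl)-5-RC-dec-8-en-2-yn-5-ol
Conditions: Pr4N[RuO4] (5 mol %), NMO (4 equiv), 4 Å MS, MeCN, 40 °C
Reagents that add atoms: 4-methylmorpholine N-oxide, C[N+]1([O-])CCOCC1
Why: Perruthenate-catalysed sulfide oxidation goes through the sulfoxide to the sulfone without touching alkene, alkyne, tertiary alcohol or alkyl bromide, and removes the thioether before the rhodium step.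

Step 18
Reactants: 23 (E)-8-methyl-10-(phenylsulfonyl)-5-RC-dec-8-en-2-yn-5-ol
Product: 24 dimethylsilyl ether of 23 (O7–SiHMe2)
Conditions: ClSiMe2H, Et3N, DMAP (cat.), CH2Cl2, 0 °C → rt
Reagents that add atoms: chlorodimethylsilane, C[SiH](C)Cl
Why: O-silylation of the hindered tertiary alcohol with a small chlorosilane installs the Si–H needed for the tethered alkyne functionalisation.

Step 19
Reactants: 24 dimethylsilyl ether of 23
Product: 25 (Z)-2-[2,2-dimethyl-5-RC-5-((E)-3-methyl-5-(phenylsulfonyl)pent-3-enyl)-1,2-oxasilolan-3-ylidene]propanal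
Conditions: Rh(acac)(CO)2 (3 mol %), CO (20 atm), toluene, 70 °C
Reagents that add atoms: carbon monoxide, [C-]#[O+]
Why: Intramolecular rhodium-catalysed silylformylation of a homopropargylic hydrosilyl ether: 5-exo-dig syn addition places silicon on the proximal alkyne carbon (C5) and the formyl carbon (C3) on the distal one (C4), so Si and C3 are cis by construction and the tetrasubstituted alkene has the geometry needed in the ring.

Step 20
Reactants: 25 oxasilolane enal
Product: 26 (Z)-2-[2,2-dimethyl-5-RC-5-((E)-3-methyl-5-(phenylsulfonyl)pent-3-enyl)-1,2-oxasilolan-3-ylidene]propan-1-ol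
Conditions: i-Bu2AlH, CH2Cl2, −78 °C
Reagents that add atoms: none
Why: 1,2-Reduction of the enal by an aluminium hydride; the alkoxysilane ring and the sulfone are inert at −78 °C.

Step 21
Reactants: 26 oxasilolane allylic alcohol
Product: 28 allylic chloride (C3–Cl) corresponding to 26, via mesylate 27 (not isolated)
Conditions: MsCl, Et3N, CH2Cl2, −40 °C; LiCl, THF, 0 °C → rt
Reagents that add atoms: lithium chloride, [Li+].[Cl-]; methanesulfonyl chloride, CS(Cl)(=O)=O (mesyl group of 27 only)
Why: Mesylation and chloride displacement give the primary allylic chloride without allylic shift, because SN2′ attack at the fully substituted silyl-bearing carbon is blocked.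

Step 22
Reactants: 28 allylic chloride
Product: 29 siloxane-bridged (1(10)E,4E)-cyclodecadiene carrying PhSO2 on C2 (C2 epimers)
Conditions: LiHMDS (1.2 equiv), THF, −78 → 0 °C, slow addition to 0.002 M
Reagents that add atoms: none
Why: Intramolecular alkylation of the sulfone-stabilised allylic carbanion by the allylic chloride closes the ten-membered ring at C2–C3 (α-attack) without touching either alkene geometry; the C2 stereocentre is removed in step 23.

Step 23
Reactants: 29 macrocyclic sulfone
Product: 30 siloxane-bridged (1(10)E,4E)-cyclodecadiene: ring C7–C8–C9–C10(CH3)=C1–C2–C3–C4(CH3)=C5–C6, with C5–SiMe2–O–C7 and RC on C7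
Conditions: PdCl2(dppp) (10 mol %), LiBHEt3 (2 equiv), THF, 0 °C
Reagents that add atoms: none
Why: Palladium-catalysed reductive desulfonylation: zerovalent palladium ionises the allylic sulfone and hydride goes to the less substituted allyl terminus (C2), keeping the position and geometry of C1=C10, while the neopentyl-type secondary bromide and the siloxane should be too hindered to be reduced at 0 °C.

Step 24
Reactants: 30 siloxane-bridged cyclodecadiene
Product: 32 O7-(hydroxydimethylsilyl) ether of the 1-bromo-Δ4-octalin (C10 angular CH3; C1 equatorial Br; C4=C5; RC on C7), via bromosilyl ether 31 (not isolated)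
Conditions: Et2SBr·SbCl5Br (1.1 equiv), MeNO2, −25 °C, 5 min; then aq. NaHCO3/Na2SO3, 0 °C (Si–Br → Si–OH)
Reagents that add atoms: bromodiethylsulfonium bromopentachloroantimonate, CC[S+](Br)CC.Br[Sb-](Cl)(Cl)(Cl)(Cl)Cl (bromine on C1; bromine on silicon in 31 only); water, O (silanol oxygen of 32)
Why: The bromosulfonium salt transfers Br+ to C1 of the exposed trisubstituted C1=C10 alkene, and as the bromonium opens at C10 the silicon-bearing C5 attacks C10 across the ring, after which the β-silyl cation at C4 loses silicon to give C4=C5 regiospecifically. Silicon stays on O7 and takes up halide from the antimonate (drawn as the bromosilyl ether 31), and the aqueous bicarbonate work-up hydrolyses that Si–Br bond, so water supplies the silanol oxygen of 32. The closest known reaction types are the electrophile-induced transannular cyclisation of germacrene-type cyclodeca-1(10),4-dienes to eudesmanes and the vinylsilane-terminated cation–alkene cyclisation. The single C5–C10 bond closes ring A in the 6-endo mode (both carbons of each alkene lie in that ring) and ring B in the 6-exo mode (one carbon of each alkene). C1 is set by anti addition across the (E)-alkene, which makes bromine equatorial and cis to the C10 methyl, and C10 is set relative to C7 by the O7–Si–C5 bridge, which fits only when C7–O and C5–Si are syn-axial in the chair–chair transition state, that is with ring C equatorial and the C10 methyl trans to O7. The step needs Br+ to choose C1=C10 over the silylated alkene and O7 not to capture C10, and the substrate should secure both, because the tetrasubstituted alkoxysilyl alkene is the more hindered one, its oxygen-substituted silicon being a weaker donor, and O7 is tied up in the siloxane.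

Step 25
Reactants: 32 silanol-protected bromo-octalin
Product: 33 bromo-octalin diol (free C7–OH and C2'–OH, C4=C5)
Conditions: Me2BBr (3 equiv), CH2Cl2, −78 °C; aq. NaHCO3, THF, rt; then AcOH–THF–H2O (3:1:1), rt
Reagents that add atoms: none
Why: Lewis-acid cleavage of the MOM acetal by the bromoborane at −78 °C (through the bromomethyl ether, hydrolysed on the bicarbonate quench) and mild aqueous-acid hydrolysis of the labile O7–SiMe2OH bond free both hydroxyls under conditions that spare the tetrasubstituted alkene and the bromides.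

Step 26
Reactants: 33 bromo-octalin diol
Product: 34 4,5-epoxide, oxygen cis to C7–OH and trans to the C10 methyl
Conditions: VO(acac)2 (5 mol %), t-BuOOH (1.5 equiv), CH2Cl2, 0 °C → rt
Reagents that add atoms: tert-butyl hydroperoxide, CC(C)(C)OO
Why: Hydroxyl-directed vanadium-catalysed epoxidation: the axial homoallylic C7–OH delivers the peroxide to its own face of C4=C5, which is also the face anti to the angular methyl, so the epoxide oxygen becomes the C5–OH of the target.

Step 27
Reactants: 34 4,5-epoxide
Product: 35 neoirietetraol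
Conditions: 0.1 M aq. HClO4, THF, 0 °C → rt
Reagents that add atoms: water, O
Why: Acid-catalysed epoxide hydrolysis with trans-diaxial opening: water attacks C4 anti to the epoxide oxygen (backside attack at the ring-fusion carbon C5 would force a cis-decalin), giving axial C4–OH trans to the retained axial C5–OH.

**Compound list**
1 | 2,2-dimethylcyclopentane-1,3-dione | CC1(C)C(=O)CCC1=O | starting material
2 | (S)-3-hydroxy-2,2-dimethylcyclopentan-1-one | CC1(C)[C@@H](O)CCC1=O | intermediate
3 | (S)-3-(tert-butyldimethylsilyloxy)-2,2-dimethylcyclopentan-1-one | CC1(C)[C@@H](O[Si](C)(C)C(C)(C)C)CCC1=O | intermediate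
4 | (S)-4-(tert-butyldimethylsilyloxy)-5,5-dimethylcyclopent-1-en-1-yl triflate | CC1(C)[C@@H](O[Si](C)(C)C(C)(C)C)CC=C1OS(=O)(=O)C(F)(F)F | intermediate
5 | methyl (S)-4-(tert-butyldimethylsilyloxy)-5,5-dimethylcyclopent-1-ene-1-carboxylate | CC1(C)[C@@H](O[Si](C)(C)C(C)(C)C)CC=C1C(=O)OC | intermediate
6 | methyl (2S,4S)-4-(tert-butyldimethylsilyloxy)-5,5-dimethyl-2-(pinacolboryl)cyclopentane-1-carboxylate | CC1(C)[C@@H](O[Si](C)(C)C(C)(C)C)C[C@H](B2OC(C)(C)C(C)(C)O2)C1C(=O)OC | intermediate (not isolated)
7 | methyl (2S,4S)-4-(tert-butyldimethylsilyloxy)-2-hydroxy-5,5-dimethylcyclopentane-1-carboxylate | CC1(C)[C@@H](O[Si](C)(C)C(C)(C)C)C[C@H](O)C1C(=O)OC | intermediate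
8 | methyl (1R,2S,4S)-4-(tert-butyldimethylsilyloxy)-2-hydroxy-1,5,5-trimethylcyclopentane-1-carboxylate | CC1(C)[C@@H](O[Si](C)(C)C(C)(C)C)C[C@H](O)[C@]1(C)C(=O)OC | intermediate
9 | methyl (1R,2S,4S)-4-(tert-butyldimethylsilyloxy)-2-(methoxymethoxy)-1,5,5-trimethylcyclopentane-1-carboxylate | CC1(C)[C@@H](O[Si](C)(C)C(C)(C)C)C[C@H](OCOC)[C@]1(C)C(=O)OC | intermediate
10 | methyl (1R,2S,4S)-4-hydroxy-2-(methoxymethoxy)-1,5,5-trimethylcyclopentane-1-carboxylate | CC1(C)[C@@H](O)C[C@H](OCOC)[C@]1(C)C(=O)OC | intermediate
11 | methyl (1R,2S,4R)-4-bromo-2-(methoxymethoxy)-1,5,5-trimethylcyclopentane-1-carboxylate | CC1(C)[C@H](Br)C[C@H](OCOC)[C@]1(C)C(=O)OC | intermediate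
12 | 1-RC-2-chloroethan-1-one | CC1(C)[C@H](Br)C[C@H](OCOC)[C@]1(C)C(=O)CCl | intermediate
13 | but-3-yn-1-ol | C#CCCO | starting material
14 | (E)-alkenylalane from 13 (Al on C1, CH3 on C10, O–AlMe2) | C[Al](C)/C=C(C)/CCO[Al](C)C | intermediate (not isolated)
15 | (E)-3-methylpent-2-ene-1,5-diol | OCC/C(C)=C/CO | intermediate
16 | (E)-5-chloro-3-methylpent-3-en-1-ol | OCC/C(C)=C/CCl | intermediate
17 | (E)-3-methyl-5-(phenylsulfanyl)pent-3-en-1-ol | OCC/C(C)=C/CSc1ccccc1 | intermediate
18 | (E)-(5-bromo-3-methylpent-2-en-1-yl)(phenyl)sulfane | BrCC/C(C)=C/CSc1ccccc1 | intermediate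
19 | chlorohydrin: C7(OH)(CH2Cl)(RC) with the C8 chain | CC1(C)[C@H](Br)C[C@H](OCOC)[C@]1(C)[C@@](CCl)(O)CC/C(C)=C/CSc2ccccc2 | intermediate (not isolated)
20 | 2-RC-2-[(E)-3-methyl-5-(phenylsulfanyl)pent-3-en-1-yl]oxirane | CC1(C)[C@H](Br)C[C@H](OCOC)[C@]1(C)[C@@]2(OC2)CC/C(C)=C/CSc3ccccc3 | intermediate
21 | 1-propynyllithium | [Li]C#CC | starting material
22 | (E)-8-methyl-10-(phenylsulfanyl)-5-RC-dec-8-en-2-yn-5-ol | CC1(C)[C@H](Br)C[C@H](OCOC)[C@]1(C)[C@@](CC#CC)(O)CC/C(C)=C/CSc2ccccc2 | intermediate
23 | (E)-8-methyl-10-(phenylsulfonyl)-5-RC-dec-8-en-2-yn-5-ol | CC1(C)[C@H](Br)C[C@H](OCOC)[C@]1(C)[C@@](CC#CC)(O)CC/C(C)=C/CS(=O)(=O)c2ccccc2 | intermediate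
24 | dimethylsilyl ether of 23 | CC1(C)[C@H](Br)C[C@H](OCOC)[C@]1(C)[C@@](CC#CC)(O[SiH](C)C)CC/C(C)=C/CS(=O)(=O)c2ccccc2 | intermediate
25 | oxasilolane enal (Si on C5 cis to CHO) | CC1(C)[C@H](Br)C[C@H](OCOC)[C@]1(C)[C@@]2(O[Si](C)(C)/C(C2)=C(/C)C=O)CC/C(C)=C/CS(=O)(=O)c3ccccc3 | intermediate
26 | oxasilolane allylic alcohol (C3–OH) | CC1(C)[C@H](Br)C[C@H](OCOC)[C@]1(C)[C@@]2(O[Si](C)(C)/C(C2)=C(/C)CO)CC/C(C)=C/CS(=O)(=O)c3ccccc3 | intermediate
27 | mesylate of 26 | CC1(C)[C@H](Br)C[C@H](OCOC)[C@]1(C)[C@@]2(O[Si](C)(C)/C(C2)=C(/C)COS(C)(=O)=O)CC/C(C)=C/CS(=O)(=O)c3ccccc3 | intermediate (not isolated)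
28 | oxasilolane allylic chloride (C3–Cl) | CC1(C)[C@H](Br)C[C@H](OCOC)[C@]1(C)[C@@]2(O[Si](C)(C)/C(C2)=C(/C)CCl)CC/C(C)=C/CS(=O)(=O)c3ccccc3 | intermediate
29 | siloxane-bridged cyclodecadiene, PhSO2 on C2 | CC1(C)[C@H](Br)C[C@H](OCOC)[C@]1(C)[C@@]23CC/C(C)=C/C(S(=O)(=O)c4ccccc4)C/C(C)=C(/C2)[Si](C)(C)O3 | intermediate
30 | siloxane-bridged (1(10)E,4E)-cyclodecadiene (key-step precursor) | CC1(C)[C@H](Br)C[C@H](OCOC)[C@]1(C)[C@@]23CC/C(C)=C/CC/C(C)=C(/C2)[Si](C)(C)O3 | intermediate
31 | bromo-octalin, O7–SiMe2Br | CC1(C)[C@H](Br)C[C@H](OCOC)[C@]1(C)[C@@]3(O[Si](C)(C)Br)CC[C@]2(C)[C@@H](Br)CCC(C)=C2C3 | intermediate (not isolated)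
32 | bromo-octalin, O7–SiMe2OH (key-step product) | CC1(C)[C@H](Br)C[C@H](OCOC)[C@]1(C)[C@@]3(O[Si](C)(C)O)CC[C@]2(C)[C@@H](Br)CCC(C)=C2C3 | intermediate
33 | bromo-octalin diol | CC1(C)[C@H](Br)C[C@H](O)[C@]1(C)[C@@]3(O)CC[C@]2(C)[C@@H](Br)CCC(C)=C2C3 | intermediate
34 | 4,5-epoxide (O cis to C7–OH) | CC1(C)[C@H](Br)C[C@H](O)[C@]1(C)[C@@]3(O)CC[C@]2(C)[C@@H](Br)CC[C@]4(C)O[C@]24C3 | intermediate
35 | neoirietetraol | CC1(C)[C@H](Br)C[C@H](O)[C@]1(C)[C@@]1(O)CC[C@]2(C)[C@@H](Br)CC[C@@](C)(O)[C@@]2(O)C1 | target

Total step count: 27. Longest linear sequence: 23 (steps 1–10 and 15–27).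

**Steps most likely to fail**

Step 24. Bromonium formation could occur at the silylated alkene and end in bromodesilylation, or the bridged ring might not reach the crossed geometry, so that halide rather than C5 opens the bromonium; the Lewis acid could also ionise the acetal. Fallback from 30: mercury bis(trifluoroacetate), Hg(O2CCF3)2, in MeNO2 at −20 °C followed by aqueous KBr should effect the same transannular closure with loss of silicon and give the equatorial C1 organomercury bromide F1. The softer electrophile adds reversibly and is more selective for the less hindered alkene. Br2 (1.0 equiv) and LiBr in pyridine at −40 °C in the dark should then replace mercury by bromine with retention, the polar cleavage of the C–Hg bond being expected to outrun addition of the pyridine–bromine complex to the hindered tetrasubstituted alkene, rejoining the route at 32.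

Step 22. Oligomerisation or proton transfer may outrun the slow closure of the strained, bridged ten-membered ring. Fallback from 25: LiHMDS in THF at −78 °C under high dilution should add the sulfonyl carbanion to the C3 aldehyde (1,2-addition, the same C2–C3 bond), and trapping the alkoxide with methyl chloroformate gives the macrocyclic methyl carbonate F5. PdCl2(dppp) with LiBHEt3 should then remove the allylic carbonate and the allylic sulfone together, rejoining the route at 30.

Step 9. Substitution at the neopentyl-type secondary carbon may be too slow, so that elimination to the cyclopentene or participation of the ester carbonyl (lactone formation) takes over. Fallback from 10: oxidation with 1,1,1-triacetoxy-1,1-dihydro-1,2-benziodoxol-3(1H)-one gives the ketone F2, hydrazine hydrate in ethanol the hydrazone F3, and NBS in pyridine the vinyl bromide F4. Diimide (from TsNHNH2 and NaOAc) should add hydrogen syn from the face opposite to the MOM ether and the ester, which puts bromine cis to both and rejoins the route at 11.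

**Further compounds**
F1 | step 24 | C1 organomercury bromide of the bromo-octalin silanol | CC1(C)[C@H](Br)C[C@H](OCOC)[C@]1(C)[C@@]3(O[Si](C)(C)O)CC[C@]2(C)[C@@H]([Hg]Br)CCC(C)=C2C3
F2 | step 9 | methyl (1R,2S)-2-(methoxymethoxy)-1,5,5-trimethyl-4-oxocyclopentane-1-carboxylate | CC1(C)C(=O)C[C@H](OCOC)[C@]1(C)C(=O)OC
F3 | step 9 | hydrazone of F2 | CC1(C)C(=NN)C[C@H](OCOC)[C@]1(C)C(=O)OC
F4 | step 9 | methyl (1R,2S)-4-bromo-2-(methoxymethoxy)-1,5,5-trimethylcyclopent-3-ene-1-carboxylate | CC1(C)C(Br)=C[C@H](OCOC)[C@]1(C)C(=O)OC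
F5 | step 22 | siloxane-bridged cyclodecadiene with PhSO2 on C2 and OCO2CH3 on C3 | CC1(C)[C@H](Br)C[C@H](OCOC)[C@]1(C)[C@@]23CC/C(C)=C/C(S(=O)(=O)c4ccccc4)C(OC(=O)OC)/C(C)=C(/C2)[Si](C)(C)O3
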